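**Strategy.** The route rests on cutting both diene bonds, C2–C3 and C4–C5: the ten-membered carbocycle (C1–C10) with its oxygen bridge from C3 to C10 is traced back to a cis-cyclooctene in which C2=C5 is intact and O10 carries a 1-propynyl group. One π-acid-catalysed enyne cycloisomerisation of this ynol ether closes the five-membered O–C3–C2–C1–C10 ring, expands the eight-membered ring by C3 and C4, and leaves the C2=C3/C4=C5 diene, trans in the carbocycle at C2=C3 and Z at C4=C5. The feature used is that diene bridged by the furanone ring. The precursor is an L-tartrate-derived cyclooctene with C1 dioxolane, O9 silyl ether and the silyl-masked C11–C13 chlorohydrin.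

Key step: step 20

Numbering: C1 furanone C=O; C2=C3 furanone alkene; C4=C5 Z-alkene (methyl on C4); C6 lactone O–CH; C7 ring-fusion CH; C8 angelate CH; C9 carbinol CH; C10 quaternary carbon (methyl); C11 chlorohydrin carbon; C12 lactone C=O; C13 CH2Cl. "On" is the oxygen on Cn.

Remark on stereochemistry: the target is read as 6S,7S,8S,9R,10R,11R with a cis-fused lactone (H6 and H7 on one face). C8 and C9 map onto L-tartrate. The C11 configuration calls for the D-tartrate ligand in step 15.

Remark on the cyclisation substrate: C13 already carries chlorine, so no late chlorination is needed. O9 carries a silyl group, not an acetal-type group that could add to the activated ynol ether and transfer a carbon fragment. The 1,2-dichlorovinyl ether that becomes the ynol ether is installed early and also protects the tertiary O10.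

Assumption: diethyl D-tartrate, methoxyallene, methyl acrylate and all catalysts are purchased.

**Step 1**
Reactants: 1 diethyl L-tartrate
Product: 2 diethyl (2R,3R)-2-(tert-butyldimethylsilyloxy)-3-hydroxybutanedioate
Conditions: TBSCl (1.0 equiv), imidazole, DMF, 0 °C
Reagents that add atoms: tert-butyldimethylsilyl chloride CC(C)(C)[Si](C)(C)Cl
Why: Silyl ether formation on a C2-symmetric diol, where either hydroxyl gives the same monoether; the silylated carbon becomes C9 and the free carbinol C8, both taken unchanged from the chiral pool.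

**Step 2**
Reactants: 2 mono-TBS tartrate
Product: 3 ethyl (2R,3S)-2-(tert-butyldimethylsilyloxy)-3,4-dihydroxybutanoate
Conditions: BH3·SMe2, NaBH4 (5 mol%), THF, 0 °C → rt; aqueous work-up; used at once
Reagents that add atoms: none
Why: Hydroxyl-directed borane reduction: the free C8 hydroxyl forms an alkoxyborane that delivers hydride only to the adjacent ester (C7), so the α-silyloxy ester (C10) survives and no stereocentre is touched.

**Step 3**
Reactants: 3 diol ester
Product: 4 ethyl (2R)-2-(tert-butyldimethylsilyloxy)-2-[(4S)-2-(4-methoxyphenyl)-1,3-dioxolan-4-yl]acetate (both acetal epimers)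
Conditions: 4-MeOC6H4CH(OMe)2, PPTS (cat.), CH2Cl2, rt
Reagents that add atoms: 4-methoxybenzaldehyde dimethyl acetal COC(OC)c1ccc(OC)cc1
Why: Acid-catalysed transacetalisation closes the five-membered p-methoxybenzylidene acetal on the terminal 1,2-diol, masking O7/O8 and storing the future O8 PMB group.

**Step 4**
Reactants: 4 acetal ester
Product: 6 (1R)-1-(tert-butyldimethylsilyloxy)-1-[(4S)-2-(4-methoxyphenyl)-1,3-dioxolan-4-yl]propan-2-one, via Weinreb amide 5 (not isolated)
Conditions: MeNHOMe·HCl, iPrMgCl, THF, −20 °C; then MeMgBr, −20 → 0 °C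
Reagents that add atoms: methylmagnesium bromide C[Mg]Br; N,O-dimethylhydroxylamine hydrochloride CNOC.Cl (atoms only in intermediate 5)
Why: One-pot Weinreb ketone synthesis: the magnesium amide converts the ester into the N-methoxy-N-methylamide, whose chelated adduct with MeMgBr collapses to the methyl ketone only on work-up, so over-addition is avoided.

**Step 5**
Reactants: 6 methyl ketone; 7 methoxyallene
Product: 9 (1R,2R)-1-(tert-butyldimethylsilyloxy)-3-methoxy-2-methyl-1-[(4S)-2-(4-methoxyphenyl)-1,3-dioxolan-4-yl]penta-3,4-dien-2-ol, via 1-lithio-1-methoxyallene 8 (not isolated)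
Conditions: 7, n-BuLi, THF, −40 °C; then 6, −78 °C
Reagents that add atoms: n-butyllithium [Li]CCCC (lithium only in intermediate 8)
Why: 1,2-Addition of lithiated methoxyallene (an acryloyl anion equivalent) under Felkin–Anh control sets C10: the C9–OTBS bond lies anti to the incoming nucleophile and 1,3-anti induction from O8 reinforces the same face, placing O10 anti to O9 along the chain as the target requires.

**Step 6**
Reactants: 9 allenyl carbinol
Product: 10 (1R,2R)-1-(tert-butyldimethylsilyloxy)-1-[(4S)-2-(4-methoxyphenyl)-1,3-dioxolan-4-yl]-2-(2-vinyl-1,3-dioxolan-2-yl)propan-2-ol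
Conditions: HOCH2CH2OH, PPTS (cat.), CH2Cl2, −20 → 0 °C; Et3N quench
Reagents that add atoms: ethylene glycol OCCO
Why: Acid-catalysed addition of an alcohol to a 1-alkoxyallene: protonation at the central allene carbon gives a 1-methoxyallyl oxocarbenium ion that glycol captures at C1, and intramolecular transketalisation then expels methanol to leave the 2-vinyl-1,3-dioxolane without touching a stereocentre.

**Step 7**
Reactants: 10 tertiary alcohol; 11 trichloroethylene
Product: 13 O10-(E)-1,2-dichlorovinyl ether of 10, via dichloroacetylene 12 (not isolated)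
Conditions: KH, THF, 0 °C → rt; then 11, −50 °C → rt (dilute; 12 never isolated)
Reagents that add atoms: none
Why: Addition of the tertiary potassium alkoxide to dichloroacetylene generated in situ (anti addition, E ether) is the standard entry to ynol ethers from alcohols; the hindered O10 site disfavours silyl migration from O9, and the dichlorovinyl group also masks O10 against cyclisation onto C7 in steps 9 to 12.

**Step 8**
Reactants: 13 dichlorovinyl ether
Product: 14 (2S,3R,4R)-3-(tert-butyldimethylsilyloxy)-4-[(E)-1,2-dichlorovinyloxy]-2-(4-methoxybenzyloxy)-4-(2-vinyl-1,3-dioxolan-2-yl)pentan-1-ol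
Conditions: iBu2AlH, CH2Cl2, −78 → −20 °C
Reagents that add atoms: none
Why: Reductive opening of the p-methoxybenzylidene acetal: aluminium binds the less hindered primary O7, that C–O bond breaks and hydride reduces the oxocarbenium ion, leaving PMB on secondary O8 and C7 as the free alcohol.

**Step 9**
Reactants: 14 primary alcohol
Product: 15 (2R,3R,4R)-3-(tert-butyldimethylsilyloxy)-4-[(E)-1,2-dichlorovinyloxy]-2-(4-methoxybenzyloxy)-4-(2-vinyl-1,3-dioxolan-2-yl)pentanal
Conditions: Dess–Martin periodinane, NaHCO3, CH2Cl2, 0 °C; used crude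
Reagents that add atoms: none
Why: Dess–Martin oxidation under buffered, non-basic conditions gives the α-alkoxy aldehyde without epimerising C8.

**Step 10**
Reactants: 15 aldehyde; 16 methyl acrylate
Product: 17 Morita–Baylis–Hillman adduct (C7 carbinol; both epimers)
Conditions: 16 (excess), DABCO, MeOH, rt
Reagents that add atoms: none
Why: Morita–Baylis–Hillman reaction of an activated α-alkoxy aldehyde; the new C7 carbinol centre is erased in step 11, so both epimers are carried on.

**Step 11**
Reactants: 17 allylic alcohol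
Product: 18 (Z)-2-(bromomethyl)enoate (C7=C11; C13 = CH2Br)
Conditions: NBS, Me2S, CH2Cl2, 0 °C → rt
Reagents that add atoms: N-bromosuccinimide BrN1C(=O)CCC1=O
Why: Corey–Kim-type activation of the allylic alcohol as an alkoxysulfonium salt and SN2' attack of bromide transposes the alkene to the conjugated, thermodynamically preferred Z-2-(bromomethyl)enoate.

**Step 12**
Reactants: 18 allylic bromide; 19 acrolein
Product: 21 C6-hydroxy 2-methylene ester (C6/C7 syn), via allylzinc bromide 20 (not isolated)
Conditions: Zn dust, 19 (3 equiv), THF/sat. aq. NH4Cl, 0 °C → rt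
Reagents that add atoms: zinc [Zn] (zinc only in intermediate 20)
Why: Barbier allylation in which the allylzinc reacts at its γ-carbon (C7) through a chair transition state: the Z γ-substituent sits axial and gives the C6/C7 syn adduct (future cis-lactone), and acrolein adds to the C7 face anti to the C9 chain in the conformer with H8 eclipsing the alkene (allylic 1,3-strain), which sets C6 and C7.

**Step 13**
Reactants: 21 hydroxy ester
Product: 22 C6 triethylsilyl ether of 21
Conditions: TESOTf, 2,6-lutidine, CH2Cl2, −78 °C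
Reagents that add atoms: triethylsilyl triflate CC[Si](CC)(CC)OS(=O)(=O)C(F)(F)F
Why: Silyl ether formation with the triflate caps the hindered C6 hydroxyl before it can lactonise onto C12 or later open the epoxide.

**Step 14**
Reactants: 22 enoate
Product: 23 allylic alcohol (C12–OH; C11=C13)
Conditions: iBu2AlH, CH2Cl2, −78 °C
Reagents that add atoms: none
Why: 1,2-Reduction of the enoate with iBu2AlH at low temperature gives the 2-substituted allylic alcohol needed for directed epoxidation.

**Step 15**
Reactants: 23 allylic alcohol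
Product: 24 C11,C13-epoxy alcohol
Conditions: Ti(OiPr)4 (20 mol%), D-(−)-diethyl tartrate (24 mol%), t-BuOOH, 4 Å MS, CH2Cl2, −20 °C
Reagents that add atoms: tert-butyl hydroperoxide CC(C)(C)OO
Why: Sharpless asymmetric epoxidation of a 2-substituted primary allylic alcohol, in which the D-tartrate complex (reagent control) delivers oxygen to the C11=C13 face that gives the target configuration at C11, and only the alkene carrying the directing hydroxyl reacts.

**Step 16**
Reactants: 24 epoxy alcohol
Product: 25 chlorodiol (C13–Cl; C11–OH; C12–OH)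
Conditions: LiCl, AcOH, THF, rt
Reagents that add atoms: lithium chloride [Li+].[Cl-]
Why: Regioselective halide opening of the 2,2-disubstituted epoxide by SN2 attack of chloride at the unhindered C13 methylene; the C11–O bond is not broken, so C11 keeps its configuration.

**Step 17**
Reactants: 25 chlorodiol
Product: 26 acyclic diene with O11 and O12 triethylsilyl ethers
Conditions: TESOTf (3 equiv), 2,6-lutidine, CH2Cl2, −78 → 0 °C
Reagents that add atoms: triethylsilyl triflate CC[Si](CC)(CC)OS(=O)(=O)C(F)(F)F
Why: Silylation of the primary and the tertiary hydroxyl with the silyl triflate blocks epoxide re-closure under base and glycol cleavage in step 22.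

**Step 18**
Reactants: 26 acyclic diene
Product: 27 cis-cyclooctene dichlorovinyl ether
Conditions: second-generation Grubbs catalyst (H2IMes)(PCy3)Cl2Ru=CHPh (10 mol%), CH2Cl2, 40 °C, 2 mM
Reagents that add atoms: none
Why: Ring-closing metathesis of the two vinyl groups with loss of ethylene; an eight-membered ring can only hold the cis alkene, and the densely substituted chain favours the folded conformer.

**Step 19**
Reactants: 27 cyclooctene dichlorovinyl ether
Product: 29 cyclooctene 1-propynyl ether, via lithium alkynyl ether 28 (not isolated)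
Conditions: n-BuLi (2.5 equiv), THF, −78 → −40 °C; then MeI, DMPU, −78 → 0 °C; kept cold and used at once
Reagents that add atoms: iodomethane CI; n-butyllithium [Li]CCCC (lithium only in intermediate 28)
Why: Standard ynol ether synthesis from a 1,2-dichlorovinyl ether: deprotonation and loss of chloride give the chloroalkynyl ether, lithium–chlorine exchange gives the lithium alkynyl ether, and C-methylation follows; the product is kept cold because tertiary ynol ethers fragment on heating.

**Step 20**
Reactants: 29 cyclooctene 1-propynyl ether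
Product: 30 bridged ten-membered dienyl ether with C1 ketal
Conditions: Ph3PAuNTf2 (5 mol%), 2,6-di-tert-butyl-4-methylpyridine (10 mol%), 4 Å MS, CH2Cl2, −20 °C → rt
Reagents that add atoms: none
Why: Proposed new method: Ph3PAuNTf2 (monovalent gold) binds C3≡C4 and polarises the ynol ether so that C3 becomes an oxygen-stabilised electrophile; C2 of the cis-alkene attacks C3, C5 then bonds to C4 (cyclopropyl gold carbene or cyclobutene), and cleavage of the old C2–C5 bond with release of gold gives the diene. The dihydrofuran (O–C3–C2–C1–C10) closes in the 5-exo-dig mode, and the ten-membered carbocycle arises not by a cyclisation but by two-carbon expansion of the cyclooctene. The closest known reaction type is the PtCl2- or gold-catalysed single-cleavage skeletal rearrangement of 1,6-enynes, including cyclooctene-tethered enynes that give bridged ten-membered dienes; an ynol ether tethered through its own oxygen has not been used as the alkyne. No stereocentre is formed. The step needs exo regiochemistry, which the oxygen-induced polarisation of the alkyne dictates, and Z geometry at C4=C5, which follows from the cis ring fusion because the five-membered ring holds C1 and O cis on C2=C3 and so allows only the ring opening that turns C6 inward. Sieves, a hindered pyridine and low temperature protect the acid- and heat-sensitive tertiary ynol ether, and the oxygens next to it carry no transferable group (TBS on O9, cyclic ketal at C1).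

**Step 21**
Reactants: 30 dienyl ether ketal
Product: 31 furanone diol (C6–OH; C12–OH)
Conditions: AcOH/THF/H2O (3:1:1), rt
Reagents that add atoms: water O
Why: Mild aqueous acid hydrolysis: the C1 ketal of the dienyl ether is a vinylogous orthoester and collapses to the 3(2H)-furanone, and the primary and secondary TES ethers are cleaved, while the hindered tertiary TES, the TBS and the PMB ethers stay.

**Step 22**
Reactants: 31 furanone diol
Product: 33 cis-fused 6,12-lactone, via lactol 32 (not isolated)
Conditions: TEMPO (20 mol%), PhI(OAc)2 (2.5 equiv), CH2Cl2, rt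
Reagents that add atoms: none
Why: TEMPO/PhI(OAc)2 oxidative lactonisation: the oxoammonium ion oxidises the primary C12 alcohol faster than the secondary one, the cis C6 hydroxyl traps the aldehyde as the lactol, and a second oxidation gives the γ-lactone, O8 being blocked against the alternative 8,12-lactone.

**Step 23**
Reactants: 33 lactone PMB ether
Product: 34 C8 alcohol
Conditions: DDQ, CH2Cl2/pH 7 buffer (10:1), 0 °C → rt
Reagents that add atoms: none
Why: Oxidative cleavage of the PMB ether by DDQ in wet solvent frees only O8.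

**Step 24**
Reactants: 34 C8 alcohol; 35 angelic acid
Product: 37 C8 angelate, via mixed anhydride 36 (not isolated)
Conditions: 35, 2,4,6-Cl3C6H2COCl, Et3N, toluene, rt; then 34, 80 °C
Reagents that add atoms: 2,4,6-trichlorobenzoyl chloride O=C(Cl)c1c(Cl)cc(Cl)cc1Cl (atoms only in intermediate 36)
Why: Yamaguchi esterification run without DMAP: the C8 hydroxyl attacks the unhindered angeloyl carbonyl of the mixed anhydride, and the absence of a nucleophilic catalyst avoids Z to E isomerisation to the tiglate.

**Step 25**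
Reactants: 37 bis-silyl angelate
Product: 38 target CNP0272644.1
Conditions: HF·pyridine, pyridine, THF, 0 °C → rt
Reagents that add atoms: none
Why: Fluoride-mediated desilylation with acidic HF·pyridine removes the O9 TBS and O11 TES groups without closing the chlorohydrin to an epoxide or touching the esters.

**Compound list**

1 | diethyl L-tartrate | CCOC(=O)[C@H](O)[C@@H](O)C(=O)OCC | starting material
2 | diethyl (2R,3R)-2-(tert-butyldimethylsilyloxy)-3-hydroxybutanedioate | CCOC(=O)[C@H](O[Si](C)(C)C(C)(C)C)[C@@H](O)C(=O)OCC | intermediate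
3 | ethyl (2R,3S)-2-(tert-butyldimethylsilyloxy)-3,4-dihydroxybutanoate | CCOC(=O)[C@H](O[Si](C)(C)C(C)(C)C)[C@@H](O)CO | intermediate
4 | ethyl (2R)-2-(tert-butyldimethylsilyloxy)-2-[(4S)-2-(4-methoxyphenyl)-1,3-dioxolan-4-yl]acetate, both acetal epimers | CCOC(=O)[C@H](O[Si](C)(C)C(C)(C)C)[C@@H]1COC(c2ccc(OC)cc2)O1 | intermediate
5 | (2R)-2-(tert-butyldimethylsilyloxy)-N-methoxy-N-methyl-2-[(4S)-2-(4-methoxyphenyl)-1,3-dioxolan-4-yl]acetamide (Weinreb amide) | CON(C)C(=O)[C@H](O[Si](C)(C)C(C)(C)C)[C@@H]1COC(c2ccc(OC)cc2)O1 | intermediate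
6 | (1R)-1-(tert-butyldimethylsilyloxy)-1-[(4S)-2-(4-methoxyphenyl)-1,3-dioxolan-4-yl]propan-2-one | CC(=O)[C@H](O[Si](C)(C)C(C)(C)C)[C@@H]1COC(c2ccc(OC)cc2)O1 | intermediate
7 | methoxyallene (1-methoxypropa-1,2-diene) | COC=C=C | starting material
8 | 1-lithio-1-methoxyallene | [Li]C(OC)=C=C | intermediate
9 | (1R,2R)-1-(tert-butyldimethylsilyloxy)-3-methoxy-2-methyl-1-[(4S)-2-(4-methoxyphenyl)-1,3-dioxolan-4-yl]penta-3,4-dien-2-ol | C=C=C(OC)[C@](C)(O)[C@H](O[Si](C)(C)C(C)(C)C)[C@@H]1COC(c2ccc(OC)cc2)O1 | intermediate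
10 | (1R,2R)-1-(tert-butyldimethylsilyloxy)-1-[(4S)-2-(4-methoxyphenyl)-1,3-dioxolan-4-yl]-2-(2-vinyl-1,3-dioxolan-2-yl)propan-2-ol | C=CC1(OCCO1)[C@](C)(O)[C@H](O[Si](C)(C)C(C)(C)C)[C@@H]2COC(c3ccc(OC)cc3)O2 | intermediate
11 | trichloroethylene | ClC=C(Cl)Cl | starting material
12 | dichloroacetylene | ClC#CCl | intermediate
13 | (E)-1,2-dichlorovinyl ether of 10 at the tertiary oxygen O10 (C9 OTBS; O7/O8 p-methoxybenzylidene acetal; C1 dioxolane; C2 vinyl) | C=CC1(OCCO1)[C@](C)(O/C(Cl)=C\Cl)[C@H](O[Si](C)(C)C(C)(C)C)[C@@H]2COC(c3ccc(OC)cc3)O2 | intermediate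
14 | (2S,3R,4R)-3-(tert-butyldimethylsilyloxy)-4-[(E)-1,2-dichlorovinyloxy]-2-(4-methoxybenzyloxy)-4-(2-vinyl-1,3-dioxolan-2-yl)pentan-1-ol (C7 alcohol, O8 PMB) | C=CC1(OCCO1)[C@](C)(O/C(Cl)=C\Cl)[C@H](O[Si](C)(C)C(C)(C)C)[C@@H](OCc2ccc(OC)cc2)CO | intermediate
15 | (2R,3R,4R)-3-(tert-butyldimethylsilyloxy)-4-[(E)-1,2-dichlorovinyloxy]-2-(4-methoxybenzyloxy)-4-(2-vinyl-1,3-dioxolan-2-yl)pentanal (C7 aldehyde) | C=CC1(OCCO1)[C@](C)(O/C(Cl)=C\Cl)[C@H](O[Si](C)(C)C(C)(C)C)[C@@H](OCc2ccc(OC)cc2)C=O | intermediate
16 | methyl acrylate | C=CC(=O)OC | starting material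
17 | Morita–Baylis–Hillman adduct of 15: methyl 2-methylene-3-hydroxy ester, C7 carbinol as both epimers, C8–C10 as in 15 | C=CC1(OCCO1)[C@](C)(O/C(Cl)=C\Cl)[C@H](O[Si](C)(C)C(C)(C)C)[C@@H](OCc2ccc(OC)cc2)C(O)C(=C)C(=O)OC | intermediate
18 | methyl (Z)-2-(bromomethyl)alk-2-enoate: C7=C11 alkene with C8 cis to CH2Br (C13), C12 methyl ester, C8–C10 as in 15 | C=CC1(OCCO1)[C@](C)(O/C(Cl)=C\Cl)[C@H](O[Si](C)(C)C(C)(C)C)[C@@H](OCc2ccc(OC)cc2)/C=C(\CBr)C(=O)OC | intermediate
19 | acrolein | C=CC=O | starting material
20 | allylzinc bromide from 18 (zinc on C13) | C=CC1(OCCO1)[C@](C)(O/C(Cl)=C\Cl)[C@H](O[Si](C)(C)C(C)(C)C)[C@@H](OCc2ccc(OC)cc2)/C=C(\C[Zn]Br)C(=O)OC | intermediate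
21 | Barbier adduct: methyl 2-methylene ester (C11=C13, C12 ester) with C6 hydroxyl bearing the C5 vinyl group, C6/C7 syn, C6 and C7 configured as in the target | C=CC1(OCCO1)[C@](C)(O/C(Cl)=C\Cl)[C@H](O[Si](C)(C)C(C)(C)C)[C@@H](OCc2ccc(OC)cc2)[C@H]([C@@H](O)C=C)C(=C)C(=O)OC | intermediate
22 | C6 triethylsilyl ether of 21 | C=CC1(OCCO1)[C@](C)(O/C(Cl)=C\Cl)[C@H](O[Si](C)(C)C(C)(C)C)[C@@H](OCc2ccc(OC)cc2)[C@H]([C@@H](O[Si](CC)(CC)CC)C=C)C(=C)C(=O)OC | intermediate
23 | allylic alcohol: C12 CH2OH on the C11=C13 methylene unit, otherwise as 22 | C=CC1(OCCO1)[C@](C)(O/C(Cl)=C\Cl)[C@H](O[Si](C)(C)C(C)(C)C)[C@@H](OCc2ccc(OC)cc2)[C@H]([C@@H](O[Si](CC)(CC)CC)C=C)C(=C)CO | intermediate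
24 | C11,C13-epoxide of 23 with free C12 alcohol, C11 configured for the target | C=CC1(OCCO1)[C@](C)(O/C(Cl)=C\Cl)[C@H](O[Si](C)(C)C(C)(C)C)[C@@H](OCc2ccc(OC)cc2)[C@H]([C@@H](O[Si](CC)(CC)CC)C=C)[C@@]3(CO)CO3 | intermediate
25 | chlorodiol: C13 chloride, tertiary C11 hydroxyl, primary C12 hydroxyl | C=CC1(OCCO1)[C@](C)(O/C(Cl)=C\Cl)[C@H](O[Si](C)(C)C(C)(C)C)[C@@H](OCc2ccc(OC)cc2)[C@H]([C@@H](O[Si](CC)(CC)CC)C=C)[C@](CCl)(CO)O | intermediate
26 | acyclic diene: O6, O11 and O12 triethylsilyl ethers, O8 PMB, O9 TBS, O10 (E)-1,2-dichlorovinyl, C1 dioxolane, vinyl groups on C1 and C6 | C=CC1(OCCO1)[C@](C)(O/C(Cl)=C\Cl)[C@H](O[Si](C)(C)C(C)(C)C)[C@@H](OCc2ccc(OC)cc2)[C@H]([C@@H](O[Si](CC)(CC)CC)C=C)[C@](CCl)(CO[Si](CC)(CC)CC)O[Si](CC)(CC)CC | intermediate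
27 | cis-cyclooctene (ring C1, C2, C5–C10; C2=C5 cis) with O10 (E)-1,2-dichlorovinyl ether, substituents as in 26 | COc1ccc(cc1)CO[C@H]1[C@@H]([C@](CCl)(CO[Si](CC)(CC)CC)O[Si](CC)(CC)CC)[C@@H](O[Si](CC)(CC)CC)/C=C\C2(OCCO2)[C@](C)(O/C(Cl)=C\Cl)[C@@H]1O[Si](C)(C)C(C)(C)C | intermediate
28 | lithium alkynyl ether of the cyclooctene (O10–C≡C–Li) | COc1ccc(cc1)CO[C@H]1[C@@H]([C@](CCl)(CO[Si](CC)(CC)CC)O[Si](CC)(CC)CC)[C@@H](O[Si](CC)(CC)CC)/C=C\C2(OCCO2)[C@](C)(OC#C[Li])[C@@H]1O[Si](C)(C)C(C)(C)C | intermediate
29 | cyclooctene 1-propynyl ether with C1 ketal (key-step precursor) | COc1ccc(cc1)CO[C@H]1[C@@H]([C@](CCl)(CO[Si](CC)(CC)CC)O[Si](CC)(CC)CC)[C@@H](O[Si](CC)(CC)CC)/C=C\C2(OCCO2)[C@](C)(OC#CC)[C@@H]1O[Si](C)(C)C(C)(C)C | intermediate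
30 | bridged ten-membered dienyl ether with C1 ketal (C2=C3 in the dihydrofuran, C4=C5 Z) | COc1ccc(cc1)CO[C@H]1[C@@H]([C@](CCl)(CO[Si](CC)(CC)CC)O[Si](CC)(CC)CC)[C@@H](O[Si](CC)(CC)CC)/C=C(/C)C3=CC2(OCCO2)[C@](C)(O3)[C@@H]1O[Si](C)(C)C(C)(C)C | intermediate
31 | furanone diol: C1 ketone, free C6 and C12 hydroxyls, O11 TES, O8 PMB, O9 TBS | COc1ccc(cc1)CO[C@H]1[C@@H]([C@](CCl)(CO)O[Si](CC)(CC)CC)[C@@H](O)/C=C(/C)C2=CC(=O)[C@](C)(O2)[C@@H]1O[Si](C)(C)C(C)(C)C | intermediate
32 | 6,12-lactol (both anomers) | COc1ccc(cc1)CO[C@H]1[C@@H]2[C@H](/C=C(/C)C3=CC(=O)[C@](C)(O3)[C@@H]1O[Si](C)(C)C(C)(C)C)OC(O)[C@@]2(O[Si](CC)(CC)CC)CCl | intermediate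
33 | cis-fused 6,12-lactone with O8 PMB, O9 TBS, O11 TES | COc1ccc(cc1)CO[C@H]1[C@@H]2[C@H](/C=C(/C)C3=CC(=O)[C@](C)(O3)[C@@H]1O[Si](C)(C)C(C)(C)C)OC(=O)[C@@]2(O[Si](CC)(CC)CC)CCl | intermediate
34 | C8 alcohol of the lactone (O9 TBS, O11 TES) | O[C@H]1[C@@H]2[C@H](/C=C(/C)C3=CC(=O)[C@](C)(O3)[C@@H]1O[Si](C)(C)C(C)(C)C)OC(=O)[C@@]2(O[Si](CC)(CC)CC)CCl | intermediate
35 | angelic acid | C/C=C(/C)C(=O)O | starting material
36 | angelic 2,4,6-trichlorobenzoic mixed anhydride | C/C=C(/C)C(=O)OC(=O)c1c(Cl)cc(Cl)cc1Cl | intermediate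
37 | C8 angelate with O9 TBS and O11 TES | C/C=C(/C)C(=O)O[C@H]1[C@@H]2[C@H](/C=C(/C)C3=CC(=O)[C@](C)(O3)[C@@H]1O[Si](C)(C)C(C)(C)C)OC(=O)[C@@]2(O[Si](CC)(CC)CC)CCl | intermediate
38 | CNP0272644.1: 8-O-angeloyl-13-chloro-9,11-dihydroxy furanone germacranolide (6S,7S,8S,9R,10R,11R; C4=C5 Z) | C/C=C(/C)C(=O)O[C@H]1[C@@H]2[C@H](/C=C(/C)C3=CC(=O)[C@](C)(O3)[C@@H]1O)OC(=O)[C@@]2(O)CCl | target

**Totals.** Total step count: 25. Longest linear sequence: 25 steps from diethyl L-tartrate (1).

**Steps most likely to fail**

1. Step 20 (proposed new method). The ynol ether may be hydrated by traces of acid, may fragment thermally before cyclising, or may be attacked by the O8 ether or the C1 ketal oxygen in place of the alkene; a double-cleavage pathway could also scramble the diene. Fallback by known ruthenium carbene chemistry (ring-closing enyne metathesis of alkynyl ethers combined with tandem dienyne ring-closing metathesis): it sets out from acyclic diene 26, which with n-BuLi and then MeI (conditions of step 19) should give the acyclic dienyne 1-propynyl ether F1. The second-generation Grubbs catalyst (H2IMes)(PCy3)Cl2Ru=CHPh in dilute CH2Cl2 at 40 °C should then join C2 to C3 by enyne metathesis and close C4=C5 against the C5 vinyl group with loss of ethylene. The sequence comes back to the route at 30. The C4=C5 geometry would then depend on ring strain and not on the cis ring fusion.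

2. Step 12. Acrolein may add with poor facial selectivity at C7, or with poor syn/anti control at C6, since both centres rest on substrate control in an open organozinc. Fallback with catalyst control through an isolated allylboronate: it sets out from bromide 18, which on Miyaura-type borylation (B2pin2, Pd2(dba)3 as zerovalent palladium source, KOAc, toluene, 50 °C) should give the allyl pinacolboronate F2. Allylboration of acrolein through a closed chair transition state, catalysed by a chiral phosphoric acid (TRIP, the antipode chosen to reinforce the wanted face, toluene, −30 °C), should then fix C6 and C7 together. After aqueous work-up the sequence comes back to the route at 21.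

3. Step 18. Ring closure may be slow or give oligomers, because both vinyl groups sit on fully substituted or silyloxy-bearing carbons and the side chain on C7 carries two bulky silyl ethers. Fallback by closing the ring before the side chain is silylated: it sets out from chlorodiol 25, which under the same catalyst (CH2Cl2, 40 °C, 2 mM) should give the less congested cyclooctene chlorodiol F3. Bis-silylation (TESOTf, 2,6-lutidine, as in step 17) then comes back to the route at 27.

**Further compounds**

F1 | step 20 | acyclic dienyne: 26 with the O10 dichlorovinyl group replaced by 1-propynyl | C=CC1(OCCO1)[C@](C)(OC#CC)[C@H](O[Si](C)(C)C(C)(C)C)[C@@H](OCc2ccc(OC)cc2)[C@H]([C@@H](O[Si](CC)(CC)CC)C=C)[C@](CCl)(CO[Si](CC)(CC)CC)O[Si](CC)(CC)CC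
F2 | step 12 | allyl pinacolboronate: 18 with bromine on C13 replaced by the 4,4,5,5-tetramethyl-1,3,2-dioxaborolan-2-yl group | C=CC1(OCCO1)[C@](C)(O/C(Cl)=C\Cl)[C@H](O[Si](C)(C)C(C)(C)C)[C@@H](OCc2ccc(OC)cc2)/C=C(\CB3OC(C)(C)C(C)(C)O3)C(=O)OC
F3 | step 18 | cyclooctene chlorodiol: 27 with free C11 and C12 hydroxyls | COc1ccc(cc1)CO[C@H]1[C@@H]([C@](CCl)(CO)O)[C@@H](O[Si](CC)(CC)CC)/C=C\C2(OCCO2)[C@](C)(O/C(Cl)=C\Cl)[C@@H]1O[Si](C)(C)C(C)(C)C
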